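A flat product line invites the entry "equilibrium", and that is the pitfall here. Taken as substrate + reagent ⇌ product + released group, the forecast gets a constant of 8.4 from the north run and 3.1 from the north-east run, two values that do not make one constant.

| flask | substrate | reagent | remark | time |
|---|---|---|---|---|
| north | 0.20 M | 0.16 M | the very flask that is asked about, followed so far |  |
| north-east | 0.20 M | 0.080 M | run made earlier |  |
| flask | 0.20 M | 0.160 M |  | 40 min |

north run (percent of the substrate charged)

| time / min | product / % |
|---|---|
| 2.50 | 64.6 |
| 4.00 | 66.0 |
| 6.00 | 64.1 |
| 10.0 | 65.6 |
| 15.0 | 66.3 |
| 20.0 | 66.4 |
| 30.0 | 64.6 |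

north-east run (percent of the substrate charged)

| time / s | product / % |
|---|---|
| 10.0 | 12.1 |
| 15.0 | 23.0 |
| 25.0 | 33.2 |
| 40.0 | 35.5 |
| 60.0 | 33.4 |
| 80.0 | 34.6 |
| 90.0 | 34.0 |

(scatter of a reading: 1 percentage point)

- beta: at 40 min add substrate, 50.0 % of the amount charged, then wait 80 min
- alpha: at 40 min add reagent, 50.0 % of the amount charged, then wait 80 min
- zeta: at 40 min take out 90 % of the released group then present, then wait 80 min
- delta: change nothing and wait 80 min more

- additions bring no volume worth counting
- a reading or a percentage of product counts all its forms, free or not

- product, in percent of the substrate first charged, at 40 min
- the option that brings most further product ("none" if no option brings more than 2 percentage points) (beta / alpha / zeta / delta / none)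
- product present, in percent of the substrate first charged, after beta
- product present, in percent of the substrate first charged, after delta

So we keep a ledger of the limiting reagent instead. In the north flask, reagent at 0.160 M stands below substrate at 0.20 M, so its charge allows 80.0 % of product. First entry: the north readings average 65.4 %, which books 0.131 M of reagent into product. Second entry: the balance of 0.0293 M is written off, its destination unseen in these readings. The books close on the reagent yield, the share of charged reagent that ends as product: 81.7 %. The north-east plateau, averaged from 25.0 s on, reads 34.1 %, a yield of 85.4 % on half the reagent, so in these two runs, with substrate held at 0.20 M, product follows the reagent charge.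

In powers of ten, the north readings span 1.08 decades of time, reading 64.6 % first and 64.6 % last, and the asked time lies 0.125 decades further. We therefore book 65.4 % at 40 min. Beta, zeta and delta put no reagent into the ledger, so we book no gain for them. Alpha adds 0.0800 M, which at our yield buys 33 percentage points, less than the 34.6 % of substrate still unreacted.

The forecast gives 65.4 % now, 65.4 % after beta, 65.4 % after delta, and alpha as best, holding that “the plateau is exhaustion, not equilibrium”. For alpha it reckons about 24 points, which differs from our figure.

The flask gives 65.8 %, with 65.8 % after beta and 65.8 % after delta, and its equations are these:

    substrate + reagent + released group → product + 2 released group (k = 34.3 L² mol⁻² s⁻¹)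
    substrate + reagent → product + released group (k = 0.0130 L mol⁻¹ s⁻¹)
    2 reagent → homo dimer (k = 0.140 L mol⁻¹ s⁻¹)
    reagent + product ⇌ idle adduct, settled at all times (K = 19.0 L mol⁻¹)

Alpha brings 34 points, and 0 % of the charged reagent stands free at 40.0 min. The reagent yield of this flask now reads 82.3 %. Carried to the neighbour flask charged with 0.27 M of reagent, our 81.7 % books 0.221 M of product, above its 0.20 M of substrate. That neighbour stands at 100 % product at 40.0 min, idle adduct counted in, with 0 % of its substrate left.

Readings and results are calculated on assumed constants, and the scatter is random.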